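**Retrosynthetic overview**
1. The strategy rests on the dienone ring C1'–C6': its quaternary C4' (methyl, geranyl) lies between the two enolised ketone carbons C3' and C5', and C2' carries the acetyl group. The ring is therefore a folded 3,5,7-triketo ester, the stereocentre can be set in an open chain, and no dearomatisation is needed.
2. Last disconnection: the methylene bridge, made from C6' of trione 9 and the o-quinone methide released from Mannich base 13 of the geranylated butyrylphloroglucinol (aromatic ring taken from phloroglucinol).
3. Key disconnection: the C1'–C2' bond of the trione ring, by Claisen closure of the central diketone carbon C6 of triketo ester 8 onto its ester carbonyl C1; this is the only ring formed in the route.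
4. Triketo ester 8 comes from keto aldehyde 6: Roskamp homologation builds the keto ester arm, and dianion acetylation of the remaining acetyl group builds the diketone arm.
5. The quaternary carbon comes from methyl (R)-3-hydroxybutanoate by two Frater–Seebach alkylations (geranyl, then methyl); the carbinol carbon is later oxidised to the acetyl carbon.

Key step: step 7

Remark: "geranyl" means (2E)-3,7-dimethylocta-2,6-dien-1-yl; β-triketone units are drawn as one enol tautomer and their R/S descriptors refer to that form; the key precursor is carried as the ethyl ester (ethyl diazoacetate is the commercial diazo ester), a spectator group that is lost in the ring closure.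

Step 1
Reactants: 1 methyl (3R)-3-hydroxybutanoate; 2 geranyl bromide
Product: 3 methyl (2R,3R)-2-geranyl-3-hydroxybutanoate
Conditions: LDA (2.2 equiv), THF, −78 → −20 °C; then 2, DMPU, −78 → 0 °C; aq. NH4Cl
Reagents that add atoms: none
Why: Frater–Seebach alkylation, in which the lithium-chelated alkoxide–enolate dianion should take up the allylic bromide on the face anti to the C3 methyl group of the chelate, setting C2 as R (anti product).

Step 2
Reactants: 3 methyl (2R,3R)-2-geranyl-3-hydroxybutanoate
Product: 4 methyl (2S,3R)-2-geranyl-3-hydroxy-2-methylbutanoate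
Conditions: LDA (2.3 equiv), THF, −78 → −10 °C; then MeI (3 equiv), DMPU, −78 → 0 °C; aq. NH4Cl
Reagents that add atoms: iodomethane, CI
Why: Second Frater–Seebach alkylation, in which the tetrasubstituted chelated enolate should again react on the face anti to the C3 methyl group, so methyl enters where geranyl entered before and the 3R carbinol sets the quaternary carbon as 2S (the order geranyl-then-methyl fixes this configuration).

Step 3
Reactants: 4 methyl (2S,3R)-2-geranyl-3-hydroxy-2-methylbutanoate
Product: 5 (2R,3R)-2-geranyl-2-methylbutane-1,3-diol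
Conditions: LiAlH4, THF, 0 °C → rt; Fieser work-up
Reagents that add atoms: none
Why: Hydride reduction of the ester to the primary alcohol, which leaves the isolated alkenes and the quaternary centre untouched.

Step 4
Reactants: 5 (2R,3R)-2-geranyl-2-methylbutane-1,3-diol
Product: 6 (2R)-2-geranyl-2-methyl-3-oxobutanal
Conditions: Dess–Martin periodinane (2.5 equiv), pyridine, CH2Cl2, 0 °C → rt; used without storage
Reagents that add atoms: none
Why: Dess–Martin oxidation of both hydroxyl groups under buffered, non-nucleophilic conditions should give the non-enolisable β-keto aldehyde; the carbinol centre is erased on purpose and the quaternary centre has no α-hydrogen to lose.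

Step 5
Reactants: 6 (2R)-2-geranyl-2-methyl-3-oxobutanal
Product: 7 ethyl (4S)-4-geranyl-4-methyl-3,5-dioxohexanoate
Conditions: N2CHCO2Et (1.2 equiv), SnCl2 (15 mol%), CH2Cl2, rt
Reagents that add atoms: ethyl diazoacetate, CCOC(=O)C=[N+]=[N-]
Why: Roskamp homologation, in which the tin(II)-activated aldehyde adds the diazo ester and loss of N2 with a 1,2-hydride shift gives the β-keto ester, while the hindered ketone and the trisubstituted alkenes should not react.

Step 6
Reactants: 7 ethyl (4S)-4-geranyl-4-methyl-3,5-dioxohexanoate
Product: 8 ethyl (4S)-4-geranyl-4-methyl-3,5,7-trioxooctanoate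
Conditions: LDA (2.1 equiv), THF, −78 °C; then LiHMDS (1.0 equiv) and MeC(O)N(OMe)Me (1.1 equiv), −78 → −20 °C; cold pH 5 buffer
Reagents that add atoms: N-methoxy-N-methylacetamide, CC(=O)N(C)OC
Why: Weiler-type dianion acylation, in which the keto ester is first masked as its enolate, the acetyl CH3 is then the only acidic site left (C4 is quaternary), and its lithium enolate is acylated by the Weinreb amide, with LiHMDS taking up the acidic proton of the new diketone.

Step 7
Reactants: 8 ethyl (4S)-4-geranyl-4-methyl-3,5,7-trioxooctanoate
Product: 9 (4R)-2-acetyl-4-geranyl-3,5-dihydroxy-4-methylcyclohexa-2,5-dien-1-one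
Conditions: Mg(OMe)2 (3 equiv), MeOH, 0 → 45 °C; then cold 1 M HCl to pH 3
Reagents that add atoms: none
Why: Magnesium methoxide enolises the more acidic 5,7-diketone as a chelated diketonate, whose central carbon C6 adds to the ester carbonyl C1 held in the neighbouring magnesium keto ester chelate; the tetrahedral intermediate loses ethoxide and the new 2-acyl-1,3,5-trione is deprotonated at once, which makes the closure irreversible. The closest known reaction is the base- or magnesium-mediated Claisen (Dieckmann-type) cyclisation of 3,5,7-triketo esters to acylphloroglucinols. The six-membered ring closes in a 6-exo-trig mode (C6 onto C1). No stereocentre is formed; C4 has no α-hydrogen and is carried through unchanged, and because it is quaternary the ring cannot aromatise and should appear directly as the dienone-diol tautomer. The step needs C6-to-C1 Claisen closure to beat C2-to-C7 aldol closure and methoxide-induced retro-Claisen cleavage at the non-enolisable C3–C4–C5 diketone: the diketone is the stronger carbon acid and so is the nucleophile while its C7 carbonyl is masked as the enolate, both ketones next to C4 are tied up in magnesium chelates, and only the Claisen product forms a stabilised triketone enolate that leaves the equilibria.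

Step 8
Reactants: 10 phloroglucinol
Product: 11 1-(2,4,6-trihydroxyphenyl)butan-1-one
Conditions: PrCOCl (1.0 equiv), AlCl3 (3.5 equiv), PhNO2/CH2Cl2, 0 → 45 °C; ice/HCl
Reagents that add atoms: butanoyl chloride, CCCC(=O)Cl
Why: Friedel–Crafts acylation of the electron-rich arene, which should stop at the mono-ketone because the first acyl group deactivates the ring.

Step 9
Reactants: 11 1-(2,4,6-trihydroxyphenyl)butan-1-one; 2 geranyl bromide
Product: 12 1-(3-geranyl-2,4,6-trihydroxyphenyl)butan-1-one
Conditions: 2 (1.0 equiv), DBU (1.1 equiv), THF, 0 °C → rt; unreacted 11 recovered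
Reagents that add atoms: none
Why: C-alkylation of the acylphloroglucinol phenoxide by the allylic bromide at one of its two equivalent free ring carbons, with the stoichiometry limiting double alkylation.

Step 10
Reactants: 12 1-(3-geranyl-2,4,6-trihydroxyphenyl)butan-1-one
Product: 13 1-{3-[(dimethylamino)methyl]-5-geranyl-2,4,6-trihydroxyphenyl}butan-1-one
Conditions: CH2=NMe2+ I− (1.1 equiv), Et3N (1.1 equiv), CH2Cl2, 0 °C → rt
Reagents that add atoms: Eschenmoser's salt (N,N-dimethylmethyleneiminium iodide), C=[N+](C)C.[I-]
Why: Phenol Mannich reaction with the preformed iminium salt at the only free ring carbon, which is far more nucleophilic than the ketone α-carbon or the isolated alkenes.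

Step 11
Reactants: 9 (4R)-2-acetyl-4-geranyl-3,5-dihydroxy-4-methylcyclohexa-2,5-dien-1-one; 13 1-{3-[(dimethylamino)methyl]-5-geranyl-2,4,6-trihydroxyphenyl}butan-1-one
Product: 15 (4R)-2-acetyl-6-[(3-butanoyl-5-geranyl-2,4,6-trihydroxyphenyl)methyl]-4-geranyl-3,5-dihydroxy-4-methylcyclohexa-2,5-dien-1-one (CNP0209203.1), via o-quinone methide 14 (not isolated)
Conditions: 13 (1.2 equiv), toluene, 100 °C, N2 stream
Reagents that add atoms: none
Why: The acidic trione protonates the Mannich base, thermal loss of dimethylamine gives the o-quinone methide, and Michael addition of the only free enol carbon (C6) of 9 followed by rearomatisation should form the methylene bridge without touching the quaternary centre (o-quinone methide alkylation of a cyclic 1,3-dicarbonyl).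

**Compound list**
1 | methyl (3R)-3-hydroxybutanoate | C[C@@H](O)CC(=O)OC | starting material
2 | geranyl bromide, (2E)-1-bromo-3,7-dimethylocta-2,6-diene | CC(C)=CCC/C(C)=C/CBr | starting material
3 | methyl (2R,3R)-2-geranyl-3-hydroxybutanoate | COC(=O)[C@H](C/C=C(\C)CCC=C(C)C)[C@@H](C)O | intermediate
4 | methyl (2S,3R)-2-geranyl-3-hydroxy-2-methylbutanoate | COC(=O)[C@@](C)(C/C=C(\C)CCC=C(C)C)[C@@H](C)O | intermediate
5 | (2R,3R)-2-geranyl-2-methylbutane-1,3-diol | OC[C@@](C)(C/C=C(\C)CCC=C(C)C)[C@@H](C)O | intermediate
6 | (2R)-2-geranyl-2-methyl-3-oxobutanal | O=C[C@@](C)(C/C=C(\C)CCC=C(C)C)C(C)=O | intermediate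
7 | ethyl (4S)-4-geranyl-4-methyl-3,5-dioxohexanoate | CCOC(=O)CC(=O)[C@@](C)(C/C=C(\C)CCC=C(C)C)C(C)=O | intermediate
8 | ethyl (4S)-4-geranyl-4-methyl-3,5,7-trioxooctanoate | CCOC(=O)CC(=O)[C@@](C)(C/C=C(\C)CCC=C(C)C)C(=O)CC(C)=O | intermediate
9 | (4R)-2-acetyl-4-geranyl-3,5-dihydroxy-4-methylcyclohexa-2,5-dien-1-one | O=C1C=C(O)[C@@](C)(C/C=C(\C)CCC=C(C)C)C(O)=C1C(C)=O | intermediate
10 | phloroglucinol | Oc1cc(O)cc(O)c1 | starting material
11 | 1-(2,4,6-trihydroxyphenyl)butan-1-one | CCCC(=O)c1c(O)cc(O)cc1O | intermediate
12 | 1-(3-geranyl-2,4,6-trihydroxyphenyl)butan-1-one | CCCC(=O)c1c(O)cc(O)c(C/C=C(\C)CCC=C(C)C)c1O | intermediate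
13 | 1-{3-[(dimethylamino)methyl]-5-geranyl-2,4,6-trihydroxyphenyl}butan-1-one | CCCC(=O)c1c(O)c(CN(C)C)c(O)c(C/C=C(\C)CCC=C(C)C)c1O | intermediate
14 | o-quinone methide, 2-butanoyl-4-geranyl-3,5-dihydroxy-6-methylidenecyclohexa-2,4-dien-1-one | C=C1C(=O)C(C(=O)CCC)=C(O)C(C/C=C(\C)CCC=C(C)C)=C1O | intermediate
15 | (4R)-2-acetyl-6-[(3-butanoyl-5-geranyl-2,4,6-trihydroxyphenyl)methyl]-4-geranyl-3,5-dihydroxy-4-methylcyclohexa-2,5-dien-1-one | CCCC(=O)c1c(O)c(C/C=C(\C)CCC=C(C)C)c(O)c(CC2=C(O)[C@@](C)(C/C=C(\C)CCC=C(C)C)C(O)=C(C(C)=O)C2=O)c1O | target

**Step count**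
Total: 11 steps. Longest linear sequence: 8 steps (steps 1–7 and 11); steps 8–10 form the second branch.

**Steps most likely to fail**

Step 7 (key Claisen closure). The ring closure may lose out to aldol closure of C2 onto the C7 ketone, or methoxide may cleave the non-enolisable diketone at C4 by retro-Claisen attack. The fallback closes the ring before the acetyl group is present and resolves at the end. It sets out from 7: potassium tert-butoxide in THF should drive the Dieckmann closure of the acetyl enolate onto the ester to give the achiral 2-geranyl-2-methylcyclohexane-1,3,5-trione F1. O-acetylation with acetic anhydride/triethylamine and DMAP-mediated O-to-C acyl shift should give racemic 2-acetyl-4-geranyl-3,5-dihydroxy-4-methylcyclohexa-2,5-dien-1-one F2. Preparative chromatography on a chiral stationary phase separates it into 9 and the unwanted (4S)-enantiomer F3, and the route is rejoined at 9.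

Step 6 (dianion acetylation). Proton transfer from the newly formed diketone may quench the dianion, or the acetyl enolate may close early onto the ester and destroy the stereocentre. The fallback forms the C–C bond by aldol addition and adjusts the oxidation level afterwards. It sets out from 7: the dianion (LDA, THF, −78 °C) is trapped with acetaldehyde to give ethyl (4S)-4-geranyl-7-hydroxy-4-methyl-3,5-dioxooctanoate F4 as a mixture of C7 epimers, whose alkoxide is not acidic. Oxidation with one equivalent of Dess–Martin periodinane leads back to 8.

Step 5 (Roskamp homologation). Addition of the diazo ester to the neopentyl-type aldehyde may be slow, so that deformylation of the β-keto aldehyde or carbon instead of hydride migration takes over. The fallback uses an organozinc addition followed by oxidation. It sets out from 6: Reformatsky reaction with ethyl bromoacetate and activated zinc in THF adds selectively to the aldehyde to give ethyl (4R)-4-geranyl-3-hydroxy-4-methyl-5-oxohexanoate F5 as a mixture of C3 epimers. Dess–Martin oxidation of the carbinol returns to 7.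

**Further compounds**
F1 | step 7 | 2-geranyl-2-methylcyclohexane-1,3,5-trione | O=C1CC(=O)C(C)(C/C=C(\C)CCC=C(C)C)C(=O)C1
F2 | step 7 | racemic 2-acetyl-4-geranyl-3,5-dihydroxy-4-methylcyclohexa-2,5-dien-1-one | O=C1C=C(O)C(C)(C/C=C(\C)CCC=C(C)C)C(O)=C1C(C)=O
F3 | step 7 | (4S)-2-acetyl-4-geranyl-3,5-dihydroxy-4-methylcyclohexa-2,5-dien-1-one | O=C1C=C(O)[C@](C)(C/C=C(\C)CCC=C(C)C)C(O)=C1C(C)=O
F4 | step 6 | ethyl (4S)-4-geranyl-7-hydroxy-4-methyl-3,5-dioxooctanoate (C7 epimers) | CCOC(=O)CC(=O)[C@@](C)(C/C=C(\C)CCC=C(C)C)C(=O)CC(C)O
F5 | step 5 | ethyl (4R)-4-geranyl-3-hydroxy-4-methyl-5-oxohexanoate (C3 epimers) | CCOC(=O)CC(O)[C@@](C)(C/C=C(\C)CCC=C(C)C)C(C)=O
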